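The pyran ring is disconnected at C2–C3 and C4–C4a. An oxa-Povarov (cationic [4+2]) annulation should make both bonds in one operation. The precursor is the mixed O-aryl O-methyl acetone ketal of 2,4-dihydroxy-6-methoxyacetophenone. It ionises to an aryl oxocarbenium ion (2-oxadiene C4a=C8a–O1=C2), ethyl vinyl ether adds to C2 as the C3–C4 unit, and the electron-rich phloroglucinol ring carbon C4a, ortho to O1 and to the chelated C5 hydroxyl, closes the ring; loss of ethanol gives the chromene. The C8 prenyl group then comes from O-prenylation and para-Claisen–Cope rearrangement, and the 4-hydroxybenzyl ketone from Pd-catalysed α-arylation of the acetyl group.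

Key step: step 2

Remark on the chemistry: the target has no stereocentre and no stereogenic double bond, so it is achiral and no enantiocontrol is needed. Compounds 5, 9, 11 and 12 are racemic, and their stereocentres are removed before the target is reached.

Step 1
Reactants: 1 1-(2,4-dihydroxy-6-methoxyphenyl)ethan-1-one; 2 2-methoxypropene
Product: 3 1-[2-hydroxy-6-methoxy-4-(2-methoxypropan-2-yloxy)phenyl]ethan-1-one
Conditions: 2-methoxypropene (2 equiv), PPTS (2 mol%), CH2Cl2, 0 °C; Et3N quench, filtration through basic alumina, used at once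
Reagents that add atoms: 2-methoxypropene (2), COC(C)=C
Why: Acid-catalysed addition of a phenol to an enol ether (mixed ketal formation) should take place only at the non-chelated 4-OH, because the 2-OH is held in the hydrogen bond to the acetyl carbonyl.

Step 2
Reactants: 3 1-[2-hydroxy-6-methoxy-4-(2-methoxypropan-2-yloxy)phenyl]ethan-1-one; 4 ethyl vinyl ether
Product: 6 1-(5-hydroxy-7-methoxy-2,2-dimethyl-2H-chromen-6-yl)ethan-1-one, via 4-ethoxychroman 5 (not isolated)
Conditions: ethyl vinyl ether (1.5 equiv, slow addition), BF3·OEt2 (20 mol%), CH2Cl2, −78 → 0 °C; then CSA (10 mol%), 40 °C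
Reagents that add atoms: ethyl vinyl ether (4), C=COCC
Why: BF3 should bind the more basic methoxy oxygen of the ketal and expel methoxide to give the aryl oxocarbenium ion Ar–O+=CMe2; the enol ether adds through its CH2 terminus to this carbon (C2–C3), the resulting ethoxycarbenium ion is captured by the ortho ring carbon (Friedel–Crafts, C4–C4a) to give 4-ethoxychroman 5, and 5 loses ethanol by E1 under the acid to give the chromene. The closest known reaction type is the oxa-Povarov reaction, the stepwise cationic [4+2] annulation of aryl oxocarbenium ions from O-aryl mixed acetals with alkenes, run here with an enol ether as in the aza-Povarov reaction and the Müller-Cunradi–Pieroh acetal–vinyl ether addition. The pyran ring closes by a 6-exo-trig Friedel–Crafts attack of the arene π bond on the tethered oxocarbenium carbon. The C4 stereocentre of 5 is formed racemic and is destroyed in the elimination, so no stereocontrol is needed. The step needs site selectivity between the two ring carbons ortho to the ketal oxygen: closure is expected at the carbon flanked by the small, chelated hydroxyl (future C4a), the usual site of electrophilic substitution in 2-hydroxy-4,6-dialkoxyacetophenones, whereas the carbon next to the methoxy group (future C8) is shielded by the methoxy methyl. Slow addition of the enol ether should keep its oligomerisation below the rate of the intramolecular closure.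

Step 3
Reactants: 6 1-(5-hydroxy-7-methoxy-2,2-dimethyl-2H-chromen-6-yl)ethan-1-one; 7 prenyl bromide (1-bromo-3-methylbut-2-ene)
Product: 8 1-[7-methoxy-2,2-dimethyl-5-(3-methylbut-2-enyloxy)-2H-chromen-6-yl]ethan-1-one
Conditions: prenyl bromide (1.5 equiv), K2CO3, DMF, 50 °C
Reagents that add atoms: prenyl bromide (7), CC(C)=CCBr
Why: Williamson O-alkylation (SN2) of the only phenol should proceed in carbonate/DMF, which favours O- over C-alkylation and does not enolise the methyl ketone.

Step 4
Reactants: 8 1-[7-methoxy-2,2-dimethyl-5-(3-methylbut-2-enyloxy)-2H-chromen-6-yl]ethan-1-one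
Product: 10 1-[5-hydroxy-7-methoxy-2,2-dimethyl-8-(3-methylbut-2-enyl)-2H-chromen-6-yl]ethan-1-one, via ortho-dienone 9 (not isolated)
Conditions: Eu(fod)3 (10 mol%), PhCl, 80 °C
Reagents that add atoms: none
Why: In this para-Claisen–Cope rearrangement both ortho positions are substituted, so the first [3,3] shift gives dienone 9 that cannot enolise, a second [3,3] (Cope) shift carries the allyl unit to C8 (the only free ring carbon, para to the oxygen), tautomerisation restores the chelated phenol, the two allylic inversions return the normal prenyl group, and Eu(III) chelation between ether oxygen and acetyl carbonyl should allow the mild temperature.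

Step 5
Reactants: 10 1-[5-hydroxy-7-methoxy-2,2-dimethyl-8-(3-methylbut-2-enyl)-2H-chromen-6-yl]ethan-1-one; 11 2-(4-bromophenoxy)tetrahydro-2H-pyran
Product: 13 1-[5-hydroxy-7-methoxy-2,2-dimethyl-8-(3-methylbut-2-enyl)-2H-chromen-6-yl]-2-(4-hydroxyphenyl)ethan-1-one (target), via THP ether 12 (not isolated)
Conditions: Pd2(dba)3 (2.5 mol%), XPhos (6 mol%), NaOtBu (3 equiv), PhMe, 80 °C, argon; then 1 M HCl, MeOH/THF, rt
Reagents that add atoms: 2-(4-bromophenoxy)tetrahydro-2H-pyran (11), Brc1ccc(OC2CCCCO2)cc1
Why: Buchwald–Hartwig α-arylation of the methyl ketone should proceed through the phenoxide–enolate dianion, with the more acidic benzyl ketone product resting as its enolate (which curbs diarylation), and mild acid methanolysis of the THP acetal then frees the phenol without touching the prenyl and chromene alkenes.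

Compound list
1 | 1-(2,4-dihydroxy-6-methoxyphenyl)ethan-1-one | CC(=O)c1c(O)cc(O)cc1OC | starting material
2 | 2-methoxypropene | COC(C)=C | starting material
3 | 1-[2-hydroxy-6-methoxy-4-(2-methoxypropan-2-yloxy)phenyl]ethan-1-one | CC(=O)c1c(O)cc(OC(C)(C)OC)cc1OC | intermediate
4 | ethyl vinyl ether | C=COCC | starting material
5 | 1-(4-ethoxy-5-hydroxy-7-methoxy-2,2-dimethyl-3,4-dihydro-2H-chromen-6-yl)ethan-1-one (racemic, not isolated) | CCOC1CC(C)(C)Oc2cc(OC)c(C(C)=O)c(O)c12 | intermediate
6 | 1-(5-hydroxy-7-methoxy-2,2-dimethyl-2H-chromen-6-yl)ethan-1-one | CC(=O)c1c(OC)cc2OC(C)(C)C=Cc2c1O | intermediate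
7 | prenyl bromide (1-bromo-3-methylbut-2-ene) | CC(C)=CCBr | starting material
8 | 1-[7-methoxy-2,2-dimethyl-5-(3-methylbut-2-enyloxy)-2H-chromen-6-yl]ethan-1-one | CC(=O)c1c(OC)cc2OC(C)(C)C=Cc2c1OCC=C(C)C | intermediate
9 | 6-acetyl-7-methoxy-2,2-dimethyl-6-(2-methylbut-3-en-2-yl)-2H-chromen-5(6H)-one (racemic, not isolated) | CC(=O)C1(C(C)(C)C=C)C(OC)=CC2=C(C=CC(C)(C)O2)C1=O | intermediate
10 | 1-[5-hydroxy-7-methoxy-2,2-dimethyl-8-(3-methylbut-2-enyl)-2H-chromen-6-yl]ethan-1-one | CC(=O)c1c(OC)c(CC=C(C)C)c2OC(C)(C)C=Cc2c1O | intermediate
11 | 2-(4-bromophenoxy)tetrahydro-2H-pyran (racemic) | Brc1ccc(OC2CCCCO2)cc1 | starting material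
12 | 1-[5-hydroxy-7-methoxy-2,2-dimethyl-8-(3-methylbut-2-enyl)-2H-chromen-6-yl]-2-[4-(tetrahydro-2H-pyran-2-yloxy)phenyl]ethan-1-one (racemic, not isolated) | COc1c(CC=C(C)C)c2OC(C)(C)C=Cc2c(O)c1C(=O)Cc1ccc(OC2CCCCO2)cc1 | intermediate
13 | 1-[5-hydroxy-7-methoxy-2,2-dimethyl-8-(3-methylbut-2-enyl)-2H-chromen-6-yl]-2-(4-hydroxyphenyl)ethan-1-one | COc1c(CC=C(C)C)c2c(c(O)c1C(=O)Cc1ccc(O)cc1)C=CC(C)(C)O2 | target

Total step count: 5. Longest linear sequence: 5 steps (from 1).

Steps most likely to fail

Step 2. The ketal may ionise in the wrong sense (loss of the aryloxide instead of methoxide), the enol ether may oligomerise faster than the ring closes, or closure may occur at the carbon next to the methoxy group (poor site selectivity). The fallback is the pericyclic chromene synthesis. It sets out from 1: O-alkylation of the 4-OH with 3-chloro-3-methylbut-1-yne (K2CO3, KI, CuI cat., acetone, 60 °C) should give 1-[2-hydroxy-6-methoxy-4-(2-methylbut-3-yn-2-yloxy)phenyl]ethan-1-one F1. Heating F1 (N,N-diethylaniline, 180 °C) should trigger the aryl propargyl Claisen rearrangement, a [1,5]-hydrogen shift and oxa-6π electrocyclisation. The chelate-induced bond fixation is expected to direct the shift to the carbon between the two oxygens. This gives 6, where the route resumes at step 3.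

Step 5. The chelating phenoxide–enolate dianion may sequester the palladium, a second arylation may occur at the benzylic position, or the chromene double bond may enter a Heck-type side reaction. The fallback removes the free phenol from the coupling. It sets out from 10: NaH and MOMCl in DMF should give the MOM ether 1-[7-methoxy-5-(methoxymethoxy)-2,2-dimethyl-8-(3-methylbut-2-enyl)-2H-chromen-6-yl]ethan-1-one F2. α-Arylation of the simple ketone enolate of F2 with 1-bromo-4-(methoxymethoxy)benzene (Pd2(dba)3, XPhos, NaOtBu, PhMe, 70 °C) should give the bis-MOM deoxybenzoin 1-[7-methoxy-5-(methoxymethoxy)-2,2-dimethyl-8-(3-methylbut-2-enyl)-2H-chromen-6-yl]-2-[4-(methoxymethoxy)phenyl]ethan-1-one F3. HCl in MeOH (40 °C) should cleave both MOM groups of F3 and give target 13.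

Step 4. The prenyl ether may ionise and lose the prenyl group (return to 6), the dienone formed at the ring-fusion carbon may undergo a Cope shift into the pyran C3=C4 bond, or the second shift may stall. The fallback is direct C-alkylation instead of a sigmatropic relay. It sets out from 6: the phenoxide (NaH, toluene, then prenyl bromide, rt → 60 °C; the non-polar medium favours C-alkylation) should be alkylated at C8, the only free position para to the oxygen. This gives 10 directly, where the route resumes at step 5; any O-alkylated 8 can be recycled. No new compound is made on this way.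

Further compounds
F1 | step 2 | 1-[2-hydroxy-6-methoxy-4-(2-methylbut-3-yn-2-yloxy)phenyl]ethan-1-one | CC(=O)c1c(O)cc(OC(C)(C)C#C)cc1OC
F2 | step 5 | 1-[7-methoxy-5-(methoxymethoxy)-2,2-dimethyl-8-(3-methylbut-2-enyl)-2H-chromen-6-yl]ethan-1-one | CC(=O)c1c(OC)c(CC=C(C)C)c2OC(C)(C)C=Cc2c1OCOC
F3 | step 5 | 1-[7-methoxy-5-(methoxymethoxy)-2,2-dimethyl-8-(3-methylbut-2-enyl)-2H-chromen-6-yl]-2-[4-(methoxymethoxy)phenyl]ethan-1-one | COCOc1ccc(CC(=O)c2c(OC)c(CC=C(C)C)c3OC(C)(C)C=Cc3c2OCOC)cc1
F0 | step 4 | none | none
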